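The synthesis rests on cutting ring B of the naphthoquinone at C7–C8 and C5–C6. Ring B carries the C5 hydroxyl next to the C6 aroyl ketone, the pyranonylmethyl group at C7 and hydrogen at C8, the 2-acyl-1-naphthol pattern that arises when a homophthalic anhydride enolate adds across an ynone and loses CO2. One operation thus joins the ring C half (5,6,8-trimethoxyhomophthalic anhydride) to the ring A–pyranone half (an aryl ynone bearing the pyranonylmethyl group) and builds ring B fully substituted. The base-sensitive ynone is unveiled only in the preceding step, by neutral oxidation of its propargylic alcohol. Oxidative demethylation of ring C and ether cleavage complete the route.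

Key step: step 8

Assumption: 2,4-dimethoxy-6-methylbenzaldehyde and 4-methoxy-6-methyl-2H-pyran-2-one are bought as catalogue compounds.

Remark: atom numbers C1–C8a refer to the naphthoquinone core of the target (C1 and C4 carbonyls, C2 hydroxyl). Ring A is the dihydroxytoluoyl ring, ring B the benzenoid ring C4a–C8a, ring C the quinone ring. The benzylic carbon of the anhydride becomes C8 and its aryl-bound carbonyl becomes C5, so the C1, C2 and C4 oxygens correspond to the 5,6,8-trimethoxy pattern of the anhydride. The target is achiral; only 10 and 11 carry a (racemic, later erased) stereocentre.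

Step 1
Reactants: 1 2,4,5-trimethoxybenzoic acid
Product: 3 3,4,6-trimethoxy-2-methylbenzoic acid, via dilithiated benzoate 2 (not isolated)
Conditions: s-BuLi (2.2 equiv), TMEDA, THF, −78 °C; MeI, −78 °C → rt; aq. HCl
Reagents that add atoms: iodomethane, CI
Why: Directed ortho-metalation of the unprotected benzoic acid should remove the only hydrogen ortho to CO2Li (a carbon also flanked by a methoxy group), s-BuLi/TMEDA at −78 °C favouring this coordination-controlled site over the position between two methoxy groups, and MeI then methylates the aryllithium.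

Step 2
Reactants: 3 3,4,6-trimethoxy-2-methylbenzoic acid
Product: 5 2-(carboxymethyl)-3,4,6-trimethoxybenzoic acid, via benzylic dianion 4 (not isolated)
Conditions: LiN(iPr)2 (2.5 equiv), THF, −78 → 0 °C; CO2 (g), −78 °C; aq. HCl
Reagents that add atoms: carbon dioxide, O=C=O
Why: Lateral lithiation of the o-toluate gives a carboxylate-stabilised benzylic dianion whose carboxylation is the standard entry to homophthalic acids.

Step 3
Reactants: 5 2-(carboxymethyl)-3,4,6-trimethoxybenzoic acid
Product: 6 5,6,8-trimethoxy-1H-isochromene-1,3(4H)-dione (5,6,8-trimethoxyhomophthalic anhydride)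
Conditions: Ac2O, toluene, reflux
Reagents that add atoms: none
Why: Cyclodehydration of the 1,5-diacid through the mixed anhydride should close the six-membered cyclic anhydride.

Step 4
Reactants: 7 4-methoxy-6-methyl-2H-pyran-2-one
Product: 8 6-(bromomethyl)-4-methoxy-2H-pyran-2-one
Conditions: NBS, (PhCO2)2 (cat.), PhCF3, reflux
Reagents that add atoms: N-bromosuccinimide, O=C1CCC(=O)N1Br
Why: Wohl–Ziegler bromination, in which hydrogen abstraction from the C6 methyl gives a radical delocalised over the pyranone diene and non-polar radical conditions suppress ionic bromination at C3.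

Step 5
Reactants: 9 2,4-dimethoxy-6-methylbenzaldehyde
Product: 10 rac-1-(2,4-dimethoxy-6-methylphenyl)prop-2-yn-1-ol
Conditions: HC≡CMgBr, THF, 0 °C; aq. NH4Cl
Reagents that add atoms: ethynylmagnesium bromide, C#C[Mg]Br
Why: Grignard 1,2-addition to the aldehyde; the carbinol centre is formed racemic without control because step 7 oxidises it away.

Step 6
Reactants: 10 rac-1-(2,4-dimethoxy-6-methylphenyl)prop-2-yn-1-ol; 8 6-(bromomethyl)-4-methoxy-2H-pyran-2-one
Product: 11 rac-6-[4-(2,4-dimethoxy-6-methylphenyl)-4-hydroxybut-2-yn-1-yl]-4-methoxy-2H-pyran-2-one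
Conditions: CuI (10 mol %), n-Bu4NI (10 mol %), K2CO3, DMF, rt, argon
Reagents that add atoms: none
Why: Copper-catalysed coupling of a terminal alkyne with an activated allylic-type bromide (SN2 attack of the copper acetylide, iodide as co-catalyst); at the carbinol oxidation level the new pyranonyl-propargylic CH2 is only weakly acidic, so carbonate should not isomerise it.

Step 7
Reactants: 11 rac-6-[4-(2,4-dimethoxy-6-methylphenyl)-4-hydroxybut-2-yn-1-yl]-4-methoxy-2H-pyran-2-one
Product: 12 1-(2,4-dimethoxy-6-methylphenyl)-4-(4-methoxy-2-oxo-2H-pyran-6-yl)but-2-yn-1-one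
Conditions: Dess–Martin periodinane, CH2Cl2, 0 °C → rt; pH 7 buffer
Reagents that add atoms: none
Why: Dess–Martin oxidation of the benzylic propargylic alcohol is neutral and amine-free, so the doubly activated CH2 between alkyne and pyranone should not be isomerised to the allenyl ketone.

Step 8
Reactants: 6 5,6,8-trimethoxyhomophthalic anhydride; 12 1-(2,4-dimethoxy-6-methylphenyl)-4-(4-methoxy-2-oxo-2H-pyran-6-yl)but-2-yn-1-one
Product: 16 6-{[3-(2,4-dimethoxy-6-methylbenzoyl)-4-hydroxy-5,7,8-trimethoxynaphthalen-2-yl]methyl}-4-methoxy-2H-pyran-2-one, via sodium enolate 13 (not isolated), via allenolate Michael adduct 14 (not isolated), via keto carboxylate 15 (not isolated)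
Conditions: NaH (1.1 equiv), THF, 0 °C; then 12, 0 °C → rt; aq. HCl
Reagents that add atoms: none
Why: NaH deprotonates the benzylic CH2 of 6 (future C8) to the soft, weakly basic enolate 13, which adds to the ynone β-carbon (future C7) to give allenolate 14; its α-carbon (C6) then acylates the aryl-bound anhydride carbonyl (C5) in a 6-(enolexo)-exo-trig closure that opens the anhydride to keto carboxylate 15, and loss of CO2 with tautomerisation aromatises ring B to the C5 naphthol. The closest known reaction type is the Tamura annulation of homophthalic anhydrides with acetylenic ketones and esters to 2-acyl-1-naphthols. No stereocentre is formed. The step needs regioselectivity (C8 to C7, not 1,2-addition) and chemoselectivity over proton transfer and over the pyranone: the twisted, di-ortho-substituted aroyl carbonyl is shielded so that only the alkyne β-carbon is open to attack, 13 is too weak a base to strip the propargylic CH2 quickly, and the 4-methoxypyranone is a far poorer acceptor than the ynone. Should part of 12 isomerise to the allenyl ketone, addition of 13 to its central carbon followed by the same acylation, decarboxylation and tautomerisation would lead to the same naphthol.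

Step 9
Reactants: 16 6-{[3-(2,4-dimethoxy-6-methylbenzoyl)-4-hydroxy-5,7,8-trimethoxynaphthalen-2-yl]methyl}-4-methoxy-2H-pyran-2-one
Product: 17 6-{[3-(2,4-dimethoxy-6-methylbenzoyl)-4-hydroxy-7-methoxy-5,8-dioxo-5,8-dihydronaphthalen-2-yl]methyl}-4-methoxy-2H-pyran-2-one
Conditions: (NH4)2Ce(NO3)6 (2.5 equiv), MeCN–H2O, 0 °C
Reagents that add atoms: water, O
Why: Oxidative demethylation by tetravalent cerium of the para-dimethoxy pair C1/C4 on the most electron-rich ring should give the 2-methoxy-1,4-quinone (quinone oxygens from water), while the acyl-deactivated meta-dimethoxy ring A and the pyranone are not oxidised; even the isomeric 4-methoxy-1,2-quinone would converge on the same hydroxyquinone in step 10.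

Step 10
Reactants: 17 6-{[3-(2,4-dimethoxy-6-methylbenzoyl)-4-hydroxy-7-methoxy-5,8-dioxo-5,8-dihydronaphthalen-2-yl]methyl}-4-methoxy-2H-pyran-2-one
Product: 18 6-(2,4-dihydroxy-6-methylbenzoyl)-2,5-dihydroxy-7-[(4-hydroxy-2-oxo-2H-pyran-6-yl)methyl]naphthalene-1,4-dione (CNP0158797.0)
Conditions: BBr3 (10 equiv), CH2Cl2, −78 °C → rt; ice–water
Reagents that add atoms: none
Why: BBr3 ether cleavage (bromide attack on the methyl group of the boron-bound oxonium) should remove the two aryl methyl ethers of ring A and the two vinylogous methyl esters at quinone C2 and pyranone C4, and hydrolysis of the borates releases the target.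

Compound list
1 | 2,4,5-trimethoxybenzoic acid | COc1cc(OC)c(C(=O)O)cc1OC | starting material
2 | lithium 2-lithio-3,4,6-trimethoxybenzoate | [Li]c1c(OC)c(OC)cc(OC)c1C(=O)[O-].[Li+] | intermediate
3 | 3,4,6-trimethoxy-2-methylbenzoic acid | Cc1c(OC)c(OC)cc(OC)c1C(=O)O | intermediate
4 | lithium 2-(lithiomethyl)-3,4,6-trimethoxybenzoate | [Li]Cc1c(OC)c(OC)cc(OC)c1C(=O)[O-].[Li+] | intermediate
5 | 2-(carboxymethyl)-3,4,6-trimethoxybenzoic acid | OC(=O)Cc1c(OC)c(OC)cc(OC)c1C(=O)O | intermediate
6 | 5,6,8-trimethoxy-1H-isochromene-1,3(4H)-dione (5,6,8-trimethoxyhomophthalic anhydride) | O=C1Cc2c(OC)c(OC)cc(OC)c2C(=O)O1 | intermediate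
7 | 4-methoxy-6-methyl-2H-pyran-2-one | Cc1cc(OC)cc(=O)o1 | starting material
8 | 6-(bromomethyl)-4-methoxy-2H-pyran-2-one | BrCc1cc(OC)cc(=O)o1 | intermediate
9 | 2,4-dimethoxy-6-methylbenzaldehyde | Cc1cc(OC)cc(OC)c1C=O | starting material
10 | rac-1-(2,4-dimethoxy-6-methylphenyl)prop-2-yn-1-ol | Cc1cc(OC)cc(OC)c1C(O)C#C | intermediate
11 | rac-6-[4-(2,4-dimethoxy-6-methylphenyl)-4-hydroxybut-2-yn-1-yl]-4-methoxy-2H-pyran-2-one | Cc1cc(OC)cc(OC)c1C(O)C#CCc1cc(OC)cc(=O)o1 | intermediate
12 | 1-(2,4-dimethoxy-6-methylphenyl)-4-(4-methoxy-2-oxo-2H-pyran-6-yl)but-2-yn-1-one | Cc1cc(OC)cc(OC)c1C(=O)C#CCc1cc(OC)cc(=O)o1 | intermediate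
13 | sodium 5,6,8-trimethoxy-1-oxo-1H-isochromen-3-olate (sodium enolate of 6) | [Na+].[O-]C1=Cc2c(OC)c(OC)cc(OC)c2C(=O)O1 | intermediate
14 | sodium 1-(2,4-dimethoxy-6-methylphenyl)-3-[(4-methoxy-2-oxo-2H-pyran-6-yl)methyl]-3-(5,6,8-trimethoxy-1,3-dioxoisochroman-4-yl)propa-1,2-dien-1-olate | [Na+].[O-]C(=C=C(Cc1cc(OC)cc(=O)o1)C1C(=O)OC(=O)c2c(OC)cc(OC)c(OC)c12)c1c(C)cc(OC)cc1OC | intermediate
15 | sodium 3-(2,4-dimethoxy-6-methylbenzoyl)-5,7,8-trimethoxy-2-[(4-methoxy-2-oxo-2H-pyran-6-yl)methyl]-4-oxo-1,4-dihydronaphthalene-1-carboxylate | [Na+].[O-]C(=O)C1C(Cc2cc(OC)cc(=O)o2)=C(C(=O)c2c(C)cc(OC)cc2OC)C(=O)c2c(OC)cc(OC)c(OC)c12 | intermediate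
16 | 6-{[3-(2,4-dimethoxy-6-methylbenzoyl)-4-hydroxy-5,7,8-trimethoxynaphthalen-2-yl]methyl}-4-methoxy-2H-pyran-2-one | Cc1cc(OC)cc(OC)c1C(=O)c1c(Cc2cc(OC)cc(=O)o2)cc2c(OC)c(OC)cc(OC)c2c1O | intermediate
17 | 6-{[3-(2,4-dimethoxy-6-methylbenzoyl)-4-hydroxy-7-methoxy-5,8-dioxo-5,8-dihydronaphthalen-2-yl]methyl}-4-methoxy-2H-pyran-2-one | Cc1cc(OC)cc(OC)c1C(=O)c1c(Cc2cc(OC)cc(=O)o2)cc2c(c1O)C(=O)C=C(OC)C2=O | intermediate
18 | 6-(2,4-dihydroxy-6-methylbenzoyl)-2,5-dihydroxy-7-[(4-hydroxy-2-oxo-2H-pyran-6-yl)methyl]naphthalene-1,4-dione | Cc1cc(O)cc(O)c1C(=O)c1c(Cc2cc(O)cc(=O)o2)cc2c(c1O)C(=O)C=C(O)C2=O | target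

Total step count: 10. Longest linear sequence: 6 steps (steps 5, 6, 7, 8, 9, 10 from 9; equally steps 1, 2, 3, 8, 9, 10 from 1).

Steps most likely to fail

Step 8 (annulation). Proton transfer from the pyranonyl-propargylic CH2 of 12 to enolate 13 may outrun conjugate addition, so that the ynone is drained into its cumulenolate and oligomerises while 13 self-condenses. The fallback sets out from 9 (together with 6) and returns at 16; it leaves the pyranone out of the annulation and builds it afterwards. Aldehyde 9 is added to the lithium acetylide of 4,4-diethoxybut-1-yne (n-BuLi, THF, −78 °C) to give rac-5,5-diethoxy-1-(2,4-dimethoxy-6-methylphenyl)pent-2-yn-1-ol F1. Dess–Martin oxidation then gives 5,5-diethoxy-1-(2,4-dimethoxy-6-methylphenyl)pent-2-yn-1-one F2, whose CH2 lacks the vinylogous activation. Annulation of F2 with 6 under the conditions of step 8 should give (2,4-dimethoxy-6-methylphenyl)[3-(2,2-diethoxyethyl)-1-hydroxy-5,6,8-trimethoxynaphthalen-2-yl]methanone F3. Aqueous HCl in THF releases 2-[3-(2,4-dimethoxy-6-methylbenzoyl)-4-hydroxy-5,7,8-trimethoxynaphthalen-2-yl]acetaldehyde F4. A vinylogous Mukaiyama aldol addition of the trimethylsilyl dienol ether of 2,2,6-trimethyl-4H-1,3-dioxin-4-one (BF3·OEt2, CH2Cl2, −78 °C) gives rac-6-{3-[3-(2,4-dimethoxy-6-methylbenzoyl)-4-hydroxy-5,7,8-trimethoxynaphthalen-2-yl]-2-hydroxypropyl}-2,2-dimethyl-4H-1,3-dioxin-4-one F5. Dess–Martin oxidation gives 6-{3-[3-(2,4-dimethoxy-6-methylbenzoyl)-4-hydroxy-5,7,8-trimethoxynaphthalen-2-yl]-2-oxopropyl}-2,2-dimethyl-4H-1,3-dioxin-4-one F6. Heating in toluene (retro-[4+2] to the acylketene, capture by the ketone enol) closes 6-{[3-(2,4-dimethoxy-6-methylbenzoyl)-4-hydroxy-5,7,8-trimethoxynaphthalen-2-yl]methyl}-4-hydroxy-2H-pyran-2-one F7. Me2SO4/K2CO3 in acetone methylates the acidic pyranone hydroxyl in preference to the chelated naphthol and gives 16.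

Step 10 (global ether cleavage). The quinone may be consumed by bromide addition, reduction or ring bromination while the slower para-methoxy group of ring A and the pyranone ether are still being cleaved. The fallback sets out from 16 and returns at 18; it reverses the order of the end game so that no quinone meets the Lewis acid. Naphthol 16 is demethylated exhaustively with BBr3 (CH2Cl2, −78 °C → rt) to 6-{[3-(2,4-dihydroxy-6-methylbenzoyl)-4,5,7,8-tetrahydroxynaphthalen-2-yl]methyl}-4-hydroxy-2H-pyran-2-one F8. The 1,2,4-trihydroxylated ring C of F8 should autoxidise during an aerated work-up at pH 7 (air or O2) to the 2-hydroxy-1,4-quinone 18, so step 9 is not needed.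

Step 1 (ortho-methylation). Deprotonation may occur at the position between the two methoxy groups instead of ortho to the carboxylate, or s-BuLi may add to the lithium carboxylate. The fallback sets out from 1 and returns at 3; it introduces the methyl group by carboxylate-directed C–H activation with divalent palladium: Pd(OAc)2 (cat.), MeB(OH)2, Ag2CO3, 1,4-benzoquinone, K2HPO4, t-BuOH, 100 °C. Cyclopalladation can only take place at the single ortho C–H bond, and 3 should form directly, with no new compound on the way (F0).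

Further compounds
F1 | step 8 | rac-5,5-diethoxy-1-(2,4-dimethoxy-6-methylphenyl)pent-2-yn-1-ol | Cc1cc(OC)cc(OC)c1C(O)C#CCC(OCC)OCC
F2 | step 8 | 5,5-diethoxy-1-(2,4-dimethoxy-6-methylphenyl)pent-2-yn-1-one | Cc1cc(OC)cc(OC)c1C(=O)C#CCC(OCC)OCC
F3 | step 8 | (2,4-dimethoxy-6-methylphenyl)[3-(2,2-diethoxyethyl)-1-hydroxy-5,6,8-trimethoxynaphthalen-2-yl]methanone | Cc1cc(OC)cc(OC)c1C(=O)c1c(CC(OCC)OCC)cc2c(OC)c(OC)cc(OC)c2c1O
F4 | step 8 | 2-[3-(2,4-dimethoxy-6-methylbenzoyl)-4-hydroxy-5,7,8-trimethoxynaphthalen-2-yl]acetaldehyde | Cc1cc(OC)cc(OC)c1C(=O)c1c(CC=O)cc2c(OC)c(OC)cc(OC)c2c1O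
F5 | step 8 | rac-6-{3-[3-(2,4-dimethoxy-6-methylbenzoyl)-4-hydroxy-5,7,8-trimethoxynaphthalen-2-yl]-2-hydroxypropyl}-2,2-dimethyl-4H-1,3-dioxin-4-one | Cc1cc(OC)cc(OC)c1C(=O)c1c(CC(O)CC2=CC(=O)OC(C)(C)O2)cc2c(OC)c(OC)cc(OC)c2c1O
F6 | step 8 | 6-{3-[3-(2,4-dimethoxy-6-methylbenzoyl)-4-hydroxy-5,7,8-trimethoxynaphthalen-2-yl]-2-oxopropyl}-2,2-dimethyl-4H-1,3-dioxin-4-one | Cc1cc(OC)cc(OC)c1C(=O)c1c(CC(=O)CC2=CC(=O)OC(C)(C)O2)cc2c(OC)c(OC)cc(OC)c2c1O
F7 | step 8 | 6-{[3-(2,4-dimethoxy-6-methylbenzoyl)-4-hydroxy-5,7,8-trimethoxynaphthalen-2-yl]methyl}-4-hydroxy-2H-pyran-2-one | Cc1cc(OC)cc(OC)c1C(=O)c1c(Cc2cc(O)cc(=O)o2)cc2c(OC)c(OC)cc(OC)c2c1O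
F8 | step 10 | 6-{[3-(2,4-dihydroxy-6-methylbenzoyl)-4,5,7,8-tetrahydroxynaphthalen-2-yl]methyl}-4-hydroxy-2H-pyran-2-one | Cc1cc(O)cc(O)c1C(=O)c1c(Cc2cc(O)cc(=O)o2)cc2c(O)c(O)cc(O)c2c1O
F0 | step 1 | none | none
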